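The oxazole ring is disconnected at N3–C4 and O1–C5. Its C4–Cl beside N3 is treated as an imidoyl chloride, the trace of a lactam carbonyl, and C5, bound to O1, is a benzylic carbon para to an oxygen substituent; the ring therefore maps onto an oxazol-4(5H)-one. One thermal annulation joins 3,4,5-trichloro-1H-pyrrole-2-carboxamide (free N–H) to racemic 2-chloro-2-(4-methoxyphenyl)acetyl chloride: N-acylation makes N3–C4, then the amide oxygen displaces the benzylic chloride to make O1–C5. Deoxychlorination afterwards places the fourth chlorine and aromatises the ring with no electrophilic chlorine near the anisole; ether cleavage finishes.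

Key step: step 4

Remark on the chemistry: 4-methoxymandelic acid is taken as the racemate. The benzylic stereocentre carried through compounds 5 to 8 becomes sp2 in step 5, the target is achiral, and no stereocontrol is needed.

Step 1
Reactants: 1 2-(trichloroacetyl)pyrrole
Product: 2 2,2,2-trichloro-1-(3,4,5-trichloro-1H-pyrrol-2-yl)ethan-1-one
Conditions: SO2Cl2 (4 equiv), CHCl3, 0 °C to reflux
Reagents that add atoms: sulfuryl chloride, O=S(=O)(Cl)Cl
Why: Electrophilic aromatic chlorination in which the trichloroacetyl group tempers the pyrrole against polymerisation and blocks C2, positions 4 and 5 react first, and excess reagent with heating should force the deactivated position 3.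

Step 2
Reactants: 2 2,2,2-trichloro-1-(3,4,5-trichloro-1H-pyrrol-2-yl)ethan-1-one; 3 ammonia
Product: 4 3,4,5-trichloro-1H-pyrrole-2-carboxamide
Conditions: aq. NH3 (excess), THF, 0 °C to rt; dilute HCl work-up
Reagents that add atoms: ammonia (3), N
Why: Haloform-type acyl substitution, the standard amidation of 2-(trichloroacetyl)pyrroles, in which ammonia attacks the acyl carbon and trichloromethanide leaves as chloroform; acidification returns the neutral N–H pyrrole.

Step 3
Reactants: 5 4-methoxymandelic acid (racemic)
Product: 6 2-chloro-2-(4-methoxyphenyl)acetyl chloride (racemic)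
Conditions: SOCl2 (4 equiv), DMF (cat.), CH2Cl2, 40 °C; evaporate with PhMe, use crude at once
Reagents that add atoms: thionyl chloride, O=S(Cl)Cl
Why: Deoxychlorination with thionyl chloride converts the acid into the acyl chloride and, with p-methoxy assistance to chloride return at the benzylic carbon, the alcohol into the benzylic chloride; the racemate stays racemic.

Step 4
Reactants: 4 3,4,5-trichloro-1H-pyrrole-2-carboxamide; 6 2-chloro-2-(4-methoxyphenyl)acetyl chloride (racemic)
Product: 8 5-(4-methoxyphenyl)-2-(3,4,5-trichloro-1H-pyrrol-2-yl)oxazol-4(5H)-one (racemic), via chloro imide 7 (not isolated)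
Conditions: 6 (1.3 equiv), PhCl, 110 °C, slow N2 sweep (−HCl), no base; concentrate and carry on under N2
Reagents that add atoms: none
Why: The amide nitrogen of 4 is acylated by the acid chloride of 6 with loss of HCl to give imide 7, whose pyrrole-side carbonyl oxygen then attacks the p-methoxybenzylic carbon, expels chloride and, after loss of the imide proton, leaves the C2=N3 double bond of 8. The closest known reaction type is the preparation of 2-aryl-oxazol-4(5H)-ones from primary carboxamides and α-haloacyl halides by way of α-halo imides. The single ring is closed in the 5-exo-tet mode (O1 onto C5, chloride leaving outside the ring), and the p-methoxy group gives the benzylic carbon enough cationic character for a weak neutral oxygen nucleophile to close without base. The only new stereocentre, C5, forms racemic from racemic 6 and needs no control, because it is erased in step 5. The step needs closure through the imide oxygen (five-membered ring) and not through the pyrrole nitrogen (six-membered 4-aryl-pyrrolo[1,2-a]pyrazine-1,3-dione), and acylation at the amide and not at the pyrrole nitrogen; both should follow from keeping the pyrrole N–H neutral, since a nitrogen flanked by a ring chlorine and the acyl-bearing carbon is essentially non-nucleophilic without base.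

Step 5
Reactants: 8 5-(4-methoxyphenyl)-2-(3,4,5-trichloro-1H-pyrrol-2-yl)oxazol-4(5H)-one (racemic)
Product: 9 4-chloro-5-(4-methoxyphenyl)-2-(3,4,5-trichloro-1H-pyrrol-2-yl)oxazole
Conditions: POCl3 (neat), pyridine (1 equiv), 90 °C; quench on ice/NaHCO3
Reagents that add atoms: phosphoryl chloride, O=P(Cl)(Cl)Cl
Why: Deoxychlorination of a lactam carbonyl with phosphoryl chloride, the reaction type that turns azolones and hydroxy-azoles into chloro-azoles: the C4 oxygen is activated by phosphorylation, chloride adds and the phosphate leaves, and loss of the C5 proton aromatises the ring; chlorine arrives as chloride, so the anisole ring is untouched.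

Step 6
Reactants: 9 4-chloro-5-(4-methoxyphenyl)-2-(3,4,5-trichloro-1H-pyrrol-2-yl)oxazole
Product: 10 4-[4-chloro-2-(3,4,5-trichloro-1H-pyrrol-2-yl)-1,3-oxazol-5-yl]phenol
Conditions: BBr3 (4 equiv), CH2Cl2, −78 °C to rt; then MeOH, H2O
Reagents that add atoms: none
Why: Lewis-acid cleavage of an aryl methyl ether, in which boron binds the methoxy oxygen and bromide attacks the methyl group in an SN2 step before hydrolysis frees the phenol; the aryl and heteroaryl C–Cl bonds and the oxazole should be inert, and the excess reagent covers binding at the oxazole nitrogen and pyrrole N–H.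

Compound list
1 | 2-(trichloroacetyl)pyrrole [2,2,2-trichloro-1-(1H-pyrrol-2-yl)ethan-1-one] | O=C(c1ccc[nH]1)C(Cl)(Cl)Cl | starting material
2 | 2,2,2-trichloro-1-(3,4,5-trichloro-1H-pyrrol-2-yl)ethan-1-one | O=C(c1[nH]c(Cl)c(Cl)c1Cl)C(Cl)(Cl)Cl | intermediate
3 | ammonia | N | starting material
4 | 3,4,5-trichloro-1H-pyrrole-2-carboxamide | NC(=O)c1[nH]c(Cl)c(Cl)c1Cl | intermediate
5 | 4-methoxymandelic acid (racemic) | COc1ccc(cc1)C(O)C(O)=O | starting material
6 | 2-chloro-2-(4-methoxyphenyl)acetyl chloride (racemic) | COc1ccc(cc1)C(Cl)C(Cl)=O | intermediate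
7 | 3,4,5-trichloro-N-[2-chloro-2-(4-methoxyphenyl)acetyl]-1H-pyrrole-2-carboxamide (racemic chloro imide, not isolated) | COc1ccc(cc1)C(Cl)C(=O)NC(=O)c1[nH]c(Cl)c(Cl)c1Cl | intermediate
8 | 5-(4-methoxyphenyl)-2-(3,4,5-trichloro-1H-pyrrol-2-yl)oxazol-4(5H)-one (racemic) | COc1ccc(cc1)C1OC(=NC1=O)c1[nH]c(Cl)c(Cl)c1Cl | intermediate
9 | 4-chloro-5-(4-methoxyphenyl)-2-(3,4,5-trichloro-1H-pyrrol-2-yl)oxazole | COc1ccc(cc1)-c1oc(nc1Cl)-c1[nH]c(Cl)c(Cl)c1Cl | intermediate
10 | 4-[4-chloro-2-(3,4,5-trichloro-1H-pyrrol-2-yl)-1,3-oxazol-5-yl]phenol | Oc1ccc(-c2oc(-c3[nH]c(Cl)c(Cl)c3Cl)nc2Cl)cc1 | target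

Total step count: 6. Longest linear sequence: 5 steps (steps 1, 2, 4, 5, 6); step 3 is the one-step side branch.

Steps most likely to fail

Step 4. The acid chloride may dehydrate the primary amide to the nitrile through O-acylation, the benzylic chloride may ionise and oligomerise before the imide has formed, or the ring may close through the wrong heteroatom. The fallback reverses the order of bond formation and removes the acyl chloride from the annulation. It sets out from 6 and 4 and comes back at 8.
- Compound 6 is quenched with methanol (1.1 equiv, CH2Cl2, 0 °C) to give methyl 2-chloro-2-(4-methoxyphenyl)acetate F1.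
- Amide 4 is alkylated on oxygen by F1 with AgOTf (AgOSO2CF3, 1.1 equiv, 1,2-dichloroethane, 60 °C), a silver-assisted amide O-alkylation as in Blümlein–Lewy-type oxazole syntheses. This should give the imidate methyl 2-{[imino(3,4,5-trichloro-1H-pyrrol-2-yl)methyl]oxy}-2-(4-methoxyphenyl)acetate F2, so O1–C5 is made first.
- After a NaHCO3 wash, heating F2 in toluene should close N3–C4 by attack of the imidate nitrogen on the ester with loss of methanol, as in the Hantzsch-type route from thioamides and α-halo esters to thiazol-4-ones, giving 8.

Step 5. Activation of the weakly basic C4 oxygen may be incomplete, chloride may open the activated ring, or the C5–H oxazolone may be oxidised by air before it is chlorinated. The fallback gives up the lactam-to-chloride logic and builds the oxazole with C4–H, chlorinating last. It sets out from 2 and comes back at 9.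
- Ketone 2 acylates 2-amino-1-(4-methoxyphenyl)ethan-1-one hydrochloride (Cl.NCC(=O)c1ccc(OC)cc1; Et3N, MeCN, rt) in the same haloform-type aminolysis as step 2, to give 3,4,5-trichloro-N-[2-(4-methoxyphenyl)-2-oxoethyl]-1H-pyrrole-2-carboxamide F3.
- Robinson–Gabriel cyclodehydration (POCl3, PhMe, 90 °C) should give 5-(4-methoxyphenyl)-2-(3,4,5-trichloro-1H-pyrrol-2-yl)oxazole F4.
- One equivalent of N-chlorosuccinimide (MeCN/AcOH, rt) should chlorinate C4, the enol-ether-like carbon conjugated with the anisyl donor, to give 9. Competing chlorination ortho to the methoxy group is the cost of this path and is limited by stopping at one equivalent.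

Step 1. Chlorination may stall at the 4,5-dichloro stage, because position 3 lies next to the strongly electron-withdrawing trichloroacetyl group, or forcing may degrade the ring oxidatively. The fallback changes the order so that the halogenation runs on a more electron-rich ring. It sets out from 1 and comes back at 4.
- Compound 1 is first treated with aqueous ammonia (THF, rt) to give 1H-pyrrole-2-carboxamide F5.
- F5 is chlorinated three times with N-chlorosuccinimide (3.1 equiv, DMF, 50 °C), an electrophilic chlorination of a pyrrole deactivated only by a carboxamide, which should give 4 directly.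

Further compounds
F1 | step 4 | methyl 2-chloro-2-(4-methoxyphenyl)acetate (racemic) | COC(=O)C(Cl)c1ccc(OC)cc1
F2 | step 4 | methyl 2-{[imino(3,4,5-trichloro-1H-pyrrol-2-yl)methyl]oxy}-2-(4-methoxyphenyl)acetate (racemic) | COC(=O)C(OC(=N)c1[nH]c(Cl)c(Cl)c1Cl)c1ccc(OC)cc1
F3 | step 5 | 3,4,5-trichloro-N-[2-(4-methoxyphenyl)-2-oxoethyl]-1H-pyrrole-2-carboxamide | COc1ccc(cc1)C(=O)CNC(=O)c1[nH]c(Cl)c(Cl)c1Cl
F4 | step 5 | 5-(4-methoxyphenyl)-2-(3,4,5-trichloro-1H-pyrrol-2-yl)oxazole | COc1ccc(cc1)-c1cnc(o1)-c1[nH]c(Cl)c(Cl)c1Cl
F5 | step 1 | 1H-pyrrole-2-carboxamide | NC(=O)c1ccc[nH]1
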